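No rate constant of this chemistry is on the bench, so the argument has to start from the charges and from the two earlier runs, zeta and eta.

| flask | substrate | partner | free catalyst | impurity | remark | time |
|---|---|---|---|---|---|---|
| zeta | 0.042 M | 0.0378 M | 0.080 mM | 0.12 mM | run made earlier |  |
| eta | 0.063 M | 0.019 M | 0.080 mM | 0.12 mM | run made earlier |  |
| Tuesday's | 0.063 M | 0.0378 M | 0.080 mM | 0.12 mM |  | 2.0 h |
| Wednesday's | 0.063 M | 0.0378 M | 0.20 mM | 0.12 mM |  | 2.0 h |
| Monday's | 0.063 M | 0.0378 M | 0.60 mM | 0.12 mM |  | 2.0 h |
| Saturday's | 0.063 M | 0.0378 M | 2.0 mM | 0.12 mM |  | 2.0 h |

| run | time / min | target / % |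
|---|---|---|
| zeta | 3.00 | 6 |
| zeta | 8.00 | 11 |
| zeta | 15.0 | 17 |
| zeta | 25.0 | 18 |
| zeta | 30.0 | 22 |
| zeta | 40.0 | 28 |
| eta | 3.00 | 4 |
| eta | 6.00 | 0 |
| eta | 10.0 | 6 |
| eta | 15.0 | 8 |
| eta | 25.0 | 9 |
| eta | 40.0 | 12 |

(readings scatter by 2 percentage points)

- "hardly changes" means that all values lie within two and a half points (for a concentration: within two and a half percent of the largest)
- no earlier run changes the charge of free catalyst; that part of a forecast is a guess

1. amount of target at the end, in percent of the substrate charged for Tuesday's, Wednesday's, Monday's, Saturday's, in this order
2. the course of these numbers from the first flask to the last (falls all the way / rises all the way / rises, then falls / hardly changes / falls, then rises)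

Two chemists read this differently. The forecaster treats the charge of free catalyst as the handle on the rate, and she says plainly that this part is a guess: “Assuming rate scales with catalyst”. Her row is 31%, 43%, 54%, 58%, and its course is this: rises all the way.

The titrator looks at another pair of numbers. In both earlier runs, as in Tuesday's flask, impurity stands at 0.12 mM against 0.080 mM of free catalyst. He supposes that impurity destroys free catalyst quickly and one for one, as in a titration, and he reckons with what that fast step leaves. The surviving catalyst of Saturday's flask is 1.88 mM, that is, the charge of free catalyst minus the charge of impurity. By the same subtraction Wednesday's flask keeps 0.0800 mM and Monday's keeps 0.480 mM, while Tuesday's keeps none and has 0.0400 mM of impurity unmatched.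

On his supposition zeta had lost its catalyst, and yet its target went from 17% at 15.0 min to 28% at 40.0 min, against a scatter of 2 percentage points. So he holds that target is made without catalyst. A larger charge then buys surviving catalyst, and no earlier run shows what that does to target. He commits to no figures, but he does commit to a row that does not rise.

The simulation gives 20.1%, 18.9%, 15.7%, 14.8%, and the course is this: falls all the way. The titrator has the direction right.

    substrate + partner ⇌ target (K = 100 /M, k = 0.00690 /M/s)
    substrate + partner ⇌ isomer of the product A (K = 190 /M, k = 0.00360 /M/s)
    target + free catalyst ⇌ isomer of the product A + free catalyst, rate k3*[free catalyst]*[target] forward; the back reaction follows from the equilibrium constant (k = 0.320 /M/s)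
    free catalyst + impurity → spent catalyst (k = 41.0 /M/s)
    target ⇌ isomer of the product B (K = 6.50, k = 8.50 × 10⁻⁵ /s)

The catalysed path from target to isomer of the product A turns the row down: without it, the change from Tuesday's to Saturday's is 0 points, not −5.3 points. With 1.88 mM surviving in Saturday's flask, that forward step alone gives target a half-life of 19.2 min, short against 2.0 h. Kinetic control there gives way to thermodynamic control, and 29.1% of isomer of the product A stands over 14.8% of target. With 0.0800 mM in Wednesday's flask the same half-life is 7.52 h, long against 2.0 h. Target in Wednesday's flask ends at 18.9%.

Readings and results are calculated for substances that don't exist; noise was put on by code.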